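**Assumption:** the stereocentre in the target SMILES reads as (S), so (S)-2-methylbutanoic acid is the chiral source; compound numbers run in the forward direction of the synthesis, and 1, 5 and 10 are taken as catalogue compounds.

## Retrosynthetic overview

1. Target 12 ⇒ cut the aryl C5'–O(acyl) bond: anodic dehydrogenative C–H acyloxylation of chalcone 9 with (S)-2-methylbutanoic acid 10 as the last step; the only stereocentre is bought in 10.
2. 9 ⇒ bis-benzyl chalcone 7 (debenzylation) ⇒ Claisen–Schmidt condensation of acetophenone 4 with benzaldehyde 5 (enone C=C bond).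
3. 4 ⇒ quinol 3 (double O-methylation) ⇒ Elbs para-hydroxylation of commercial acetophenone 1.
4. No ring is formed: ring A comes from 1 and ring B from 5. Ring A goes from tri- to penta-oxygenated by two para C–H oxygenations (C3' chemical, C5' electrochemical).

## Route

Step 1
Reactants: 1 1-[2,4-bis(benzyloxy)-6-hydroxyphenyl]ethan-1-one
Product: 3 1-[2,4-bis(benzyloxy)-3,6-dihydroxyphenyl]ethan-1-one, via potassium aryl sulfate 2 (not isolated)
Conditions: K2S2O8 (1.2 equiv), 10% aq KOH/pyridine, 0 °C to rt, 24 h; then aq HCl, Na2SO3, 90 °C, 1 h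
Reagents that add atoms: potassium peroxydisulfate, [K+].[K+].[O-]S(=O)(=O)OOS(=O)(=O)[O-]
Why: Elbs persulfate oxidation: the phenoxide of 1 attacks peroxydisulfate through the carbon para to O− (C3, the only para position), giving aryl sulfate 2, which hot dilute acid hydrolyses to the quinol while the benzyl ethers and the ketone are untouched.

Step 2
Reactants: 3 1-[2,4-bis(benzyloxy)-3,6-dihydroxyphenyl]ethan-1-one
Product: 4 1-[2,4-bis(benzyloxy)-3,6-dimethoxyphenyl]ethan-1-one
Conditions: MeI (4 equiv), K2CO3 (4 equiv), DMF, 50 °C, Ar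
Reagents that add atoms: iodomethane, CI
Why: Williamson O-methylation with excess MeI/K2CO3 in warm DMF alkylates both the hindered 3-OH and the hydrogen-bonded 6-OH, and argon keeps the quinol from oxidising to the quinone.

Step 3
Reactants: 4 1-[2,4-bis(benzyloxy)-3,6-dimethoxyphenyl]ethan-1-one; 5 benzaldehyde
Product: 7 (E)-1-[2,4-bis(benzyloxy)-3,6-dimethoxyphenyl]-3-phenylprop-2-en-1-one, via aldol adduct 6 (not isolated)
Conditions: PhCHO (1.2 equiv), 50% aq KOH, EtOH, rt, 24 h
Reagents that add atoms: benzaldehyde (5), O=Cc1ccccc1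
Why: Claisen–Schmidt condensation: the methyl ketone enolate adds to non-enolisable benzaldehyde and aldol 6 dehydrates by E1cB to the conjugated (E)-enone, with no free phenol present to slow enolisation or close a flavanone.

Step 4
Reactants: 7 (E)-1-[2,4-bis(benzyloxy)-3,6-dimethoxyphenyl]-3-phenylprop-2-en-1-one
Product: 9 (E)-1-(2,4-dihydroxy-3,6-dimethoxyphenyl)-3-phenylprop-2-en-1-one, via bis(dichloroboryl) ether 8 (not isolated)
Conditions: BCl3 (5 equiv), C6HMe5 (6 equiv), CH2Cl2, −78 °C, 45 min; then H2O, −78 °C to rt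
Reagents that add atoms: none
Why: Lewis-acid debenzylation with a cation scavenger: BCl3 cleaves both ArO–Bn bonds at −78 °C, pentamethylbenzene traps the benzyl cation so the free C5' position is not benzylated, and the enone (which H2/Pd would reduce) and the methyl ethers survive at this temperature.

Step 5
Reactants: 9 (E)-1-(2,4-dihydroxy-3,6-dimethoxyphenyl)-3-phenylprop-2-en-1-one; 10 (S)-2-methylbutanoic acid
Product: 12 2,4-dihydroxy-3,6-dimethoxy-5-[(2E)-3-phenylprop-2-enoyl]phenyl (2S)-2-methylbutanoate, via cyclohexadienone tautomer 11 (not isolated)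
Conditions: 10 (6 equiv), 2,6-lutidine (2 equiv), nBu4NPF6 (0.1 M), HFIP/CH2Cl2 1:4, 4 Å MS, 9 at 0.02 M, graphite(+)/Pt(−), undivided cell, 2 mA cm−2, 2.2 F mol−1, 0 °C
Reagents that add atoms: (S)-2-methylbutanoic acid (10), CC[C@H](C)C(=O)O
Why: Proposed new method: anodic dehydrogenative C–H acyloxylation of a free polyphenolic 2'-hydroxychalcone with a stoichiometric chiral aliphatic acid; two-electron, one-proton oxidation of the electron-rich A ring at graphite (expected well below the potential for Kolbe oxidation of the carboxylate or for oxidation of the enone and B ring) gives an HFIP-stabilised phenoxonium ion, the carboxylate of 10 adds at C5' (the only unsubstituted ring carbon, para to 2'-O and ortho to 4'-O) to give dienone 11, which tautomerises irreversibly to the aryl ester whereas addition at substituted carbons is reversible; the new acyloxy group raises the oxidation potential of 12 and protects it from over-oxidation, H2 forms at the cathode, and the α-stereocentre of 10 is never enolised or decarboxylated, so (S) is carried through unchanged; closest known reaction types are anodic nuclear acetoxylation of electron-rich arenes in acetic acid/acetate and anodic phenoxonium capture to quinol esters or quinone monoketals, with the Elbs para-oxygenation as the chemical analogue.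

## Compound list

1 | 1-[2,4-bis(benzyloxy)-6-hydroxyphenyl]ethan-1-one | CC(=O)c1c(O)cc(OCc2ccccc2)cc1OCc1ccccc1 | starting material
2 | potassium 3-acetyl-2,6-bis(benzyloxy)-4-hydroxyphenyl sulfate | CC(=O)c1c(O)cc(OCc2ccccc2)c(OS(=O)(=O)[O-])c1OCc1ccccc1.[K+] | intermediate (not isolated)
3 | 1-[2,4-bis(benzyloxy)-3,6-dihydroxyphenyl]ethan-1-one | CC(=O)c1c(O)cc(OCc2ccccc2)c(O)c1OCc1ccccc1 | intermediate
4 | 1-[2,4-bis(benzyloxy)-3,6-dimethoxyphenyl]ethan-1-one | CC(=O)c1c(OC)cc(OCc2ccccc2)c(OC)c1OCc1ccccc1 | intermediate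
5 | benzaldehyde | O=Cc1ccccc1 | starting material
6 | 1-[2,4-bis(benzyloxy)-3,6-dimethoxyphenyl]-3-hydroxy-3-phenylpropan-1-one (racemic aldol adduct) | COc1cc(OCc2ccccc2)c(OC)c(OCc2ccccc2)c1C(=O)CC(O)c1ccccc1 | intermediate (not isolated)
7 | (E)-1-[2,4-bis(benzyloxy)-3,6-dimethoxyphenyl]-3-phenylprop-2-en-1-one | COc1cc(OCc2ccccc2)c(OC)c(OCc2ccccc2)c1C(=O)/C=C/c1ccccc1 | intermediate
8 | (E)-1-[2,4-bis(dichloroboryloxy)-3,6-dimethoxyphenyl]-3-phenylprop-2-en-1-one | COc1cc(OB(Cl)Cl)c(OC)c(OB(Cl)Cl)c1C(=O)/C=C/c1ccccc1 | intermediate (not isolated)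
9 | (E)-1-(2,4-dihydroxy-3,6-dimethoxyphenyl)-3-phenylprop-2-en-1-one (2',4'-dihydroxy-3',6'-dimethoxychalcone) | COc1cc(O)c(OC)c(O)c1C(=O)/C=C/c1ccccc1 | intermediate
10 | (S)-2-methylbutanoic acid | CC[C@H](C)C(=O)O | starting material
11 | 3-hydroxy-2,6-dimethoxy-4-oxo-5-[(2E)-3-phenylprop-2-enoyl]cyclohexa-2,5-dien-1-yl (2S)-2-methylbutanoate (ring sp3 carbon unspecified, both epimers) | CC[C@H](C)C(=O)OC1C(O)=C(OC)C(=O)C(C(=O)/C=C/c2ccccc2)=C1OC | intermediate (not isolated)
12 | 2,4-dihydroxy-3,6-dimethoxy-5-[(2E)-3-phenylprop-2-enoyl]phenyl (2S)-2-methylbutanoate (CNP0237988.1) | CC[C@H](C)C(=O)Oc1c(O)c(OC)c(O)c(C(=O)/C=C/c2ccccc2)c1OC | target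

## Step count and risk

Total step count: 5. Longest linear sequence: 5 steps (1 → 3 → 4 → 7 → 9 → 12).

The three steps most likely to fail:

**Step 5 (proposed anodic acyloxylation).** Risks are phenoxyl C–C/C–O dimerisation, quinone formation with trace water, and migration of the acyl group to the neighbouring 4'-OH. The fallback uses known chemistry only and sets out from 7. MgBr2·OEt2 (toluene/Et2O, reflux) cleaves only the benzyl ether ortho to the carbonyl by chelation and gives (E)-1-[4-(benzyloxy)-2-hydroxy-3,6-dimethoxyphenyl]-3-phenylprop-2-en-1-one F3. Elbs oxidation of F3 (K2S2O8, aq KOH/pyridine) para to the 2'-OH gives potassium 2-(benzyloxy)-4-hydroxy-3,6-dimethoxy-5-[(2E)-3-phenylprop-2-enoyl]phenyl sulfate F4, which acid hydrolysis converts to (E)-1-[4-(benzyloxy)-2,5-dihydroxy-3,6-dimethoxyphenyl]-3-phenylprop-2-en-1-one F5. Steglich esterification with 10 (EDC·HCl, cat. DMAP, CH2Cl2, 0 °C) acylates the only non-chelated hydroxyl and gives 2-(benzyloxy)-4-hydroxy-3,6-dimethoxy-5-[(2E)-3-phenylprop-2-enoyl]phenyl (2S)-2-methylbutanoate F6. Acidolytic debenzylation (TFA, pentamethylbenzene, rt) then comes back to the route at 12.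

**Step 1 (Elbs oxidation).** Yields for this reaction are typically modest, the chelated lipophilic phenol dissolves poorly, and starting material is usually recovered. The fallback sets out from 1 and oxidises it to the para-quinone by Teuber oxidation with Fremy's salt (ON(SO3K)2, KH2PO4, acetone/H2O), giving 2-acetyl-3,5-bis(benzyloxy)cyclohexa-2,5-diene-1,4-dione F1. Reduction with aqueous Na2S2O4 comes back to the route at 3.

**Step 4 (debenzylation beside the enone).** Risks are loss of a methyl ether (6'-OMe ortho to the carbonyl, or the crowded 3'-OMe) and C-benzylation at C5'. The fallback sets out from 4 and removes both benzyl groups before the alkene exists (H2, Pd/C, EtOAc, rt), giving 1-(2,4-dihydroxy-3,6-dimethoxyphenyl)ethan-1-one F2. Claisen–Schmidt condensation of the free diphenol with 5 (60% aq KOH, EtOH, rt, prolonged) comes back to the route at 9.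

## Further compounds

F1 | step 1 | 2-acetyl-3,5-bis(benzyloxy)cyclohexa-2,5-diene-1,4-dione | CC(=O)C1=C(OCc2ccccc2)C(=O)C(OCc2ccccc2)=CC1=O
F2 | step 4 | 1-(2,4-dihydroxy-3,6-dimethoxyphenyl)ethan-1-one | CC(=O)c1c(OC)cc(O)c(OC)c1O
F3 | step 5 | (E)-1-[4-(benzyloxy)-2-hydroxy-3,6-dimethoxyphenyl]-3-phenylprop-2-en-1-one | COc1cc(OCc2ccccc2)c(OC)c(O)c1C(=O)/C=C/c1ccccc1
F4 | step 5 | potassium 2-(benzyloxy)-4-hydroxy-3,6-dimethoxy-5-[(2E)-3-phenylprop-2-enoyl]phenyl sulfate | COc1c(OS(=O)(=O)[O-])c(OCc2ccccc2)c(OC)c(O)c1C(=O)/C=C/c1ccccc1.[K+]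
F5 | step 5 | (E)-1-[4-(benzyloxy)-2,5-dihydroxy-3,6-dimethoxyphenyl]-3-phenylprop-2-en-1-one | COc1c(O)c(OCc2ccccc2)c(OC)c(O)c1C(=O)/C=C/c1ccccc1
F6 | step 5 | 2-(benzyloxy)-4-hydroxy-3,6-dimethoxy-5-[(2E)-3-phenylprop-2-enoyl]phenyl (2S)-2-methylbutanoate | CC[C@H](C)C(=O)Oc1c(OCc2ccccc2)c(OC)c(O)c(C(=O)/C=C/c2ccccc2)c1OC
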